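**Plan**

- Retrosynthesis: the quinone is taken back to its bis-MOM hydroquinone, a hexasubstituted benzene. In indole B (the 7-prenylindole) the bonds C3–C3a and N1–C2 are cut, which opens its pyrrole ring (N1, C2, C3, C3a, C7a).
- This works because the prenyl group sits on C7, ortho to N1: it can be carried by a 2-iodo-6-prenylaniline, while C2 and C3 come from a silylalkyne already bonded to the central ring.
- Further cuts: the aryl–C3 bond to indole A (Negishi), the aryl–alkyne bond (Sonogashira), and the two ring C–H positions that each lie between OMe and OMOM (directed lithiation).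
- Forward: central ring first (reduce, protect, iodinate, alkynylate, attach indole A), the aniline in parallel (propargylation, semi-hydrogenation, aza-Claisen shift), then the pyrrole ring of indole B by heteroannulation, then desilylation, Boc and MOM removal and air oxidation.
- Stereochemistry: the target has no stereocentre and no stereogenic double bond, so nothing has to be controlled.

Key step: step 10

Assumption: compounds 1, 6, 8, 14 and 15 are taken as purchasable; partial loss of the indole N-Boc group in step 10 would be harmless because step 11 removes it.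

**Route**

Step 1
Reactants: 1 2,5-dimethoxy-1,4-benzoquinone
Product: 2 2,5-dimethoxybenzene-1,4-diol
Conditions: Na2S2O4, EtOAc/H2O, rt, under argon
Reagents that add atoms: none
Why: Dithionite reduction of a 1,4-benzoquinone to its hydroquinone is fast and should leave the two methyl ethers untouched.

Step 2
Reactants: 2 2,5-dimethoxybenzene-1,4-diol
Product: 3 1,4-dimethoxy-2,5-bis(methoxymethoxy)benzene
Conditions: MOMCl, iPr2NEt, CH2Cl2, 0 °C to rt, under argon
Reagents that add atoms: chloromethyl methyl ether, COCCl
Why: O-alkylation of both phenols (MOM ether formation) masks the oxidisable hydroquinone and turns each oxygen into a directing group for lithiation.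

Step 3
Reactants: 3 1,4-dimethoxy-2,5-bis(methoxymethoxy)benzene
Product: 5 1-iodo-2,5-dimethoxy-3,6-bis(methoxymethoxy)benzene, via aryllithium 4 (not isolated)
Conditions: n-BuLi (1.1 equiv), THF, −78 to 0 °C; then I2, THF, −78 °C
Reagents that add atoms: iodine, II
Why: Directed ortho-metalation, since each ring C–H lies between an OMe and an OMOM group; one equivalent of base should stop at the monolithio compound, which iodine traps.

Step 4
Reactants: 5 1-iodo-2,5-dimethoxy-3,6-bis(methoxymethoxy)benzene; 6 trimethylsilylacetylene
Product: 7 {[2,5-dimethoxy-3,6-bis(methoxymethoxy)phenyl]ethynyl}trimethylsilane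
Conditions: Pd(PPh3)2Cl2 (cat.), CuI (cat.), Et3N, 60 °C
Reagents that add atoms: none
Why: Sonogashira coupling of an aryl iodide with a terminal alkyne; the iodide should react on warming despite its two ortho oxygen substituents, and the silyl cap prevents double coupling.

Step 5
Reactants: 8 indole
Product: 10 tert-butyl 3-iodoindole-1-carboxylate, via 3-iodoindole 9 (not isolated)
Conditions: I2, KOH, DMF, rt; work-up; then Boc2O, DMAP (cat.), CH2Cl2, rt
Reagents that add atoms: iodine, II; di-tert-butyl dicarbonate, CC(C)(C)OC(=O)OC(=O)OC(C)(C)C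
Why: Electrophilic iodination of indole at C3, followed at once by DMAP-catalysed N-acylation, which stabilises the labile 3-iodoindole as its carbamate.

Step 6
Reactants: 7 {[2,5-dimethoxy-3,6-bis(methoxymethoxy)phenyl]ethynyl}trimethylsilane; 10 tert-butyl 3-iodoindole-1-carboxylate
Product: 13 tert-butyl 3-[2,5-dimethoxy-3,6-bis(methoxymethoxy)-4-(trimethylsilylethynyl)phenyl]indole-1-carboxylate, via aryllithium 11 (not isolated), via arylzinc chloride 12 (not isolated)
Conditions: n-BuLi (1.1 equiv), THF, −78 to −40 °C; ZnCl2, THF, −78 °C to rt; then 10, Pd(PPh3)4 (cat.), THF, 60 °C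
Reagents that add atoms: none
Why: Directed ortho-metalation of the last ring C–H (between OMe and OMOM), transmetalation to zinc and Negishi cross-coupling; the mild arylzinc should spare the Boc group, and the low lithiation temperature should keep n-BuLi off the silylalkyne.

Step 7
Reactants: 14 2-iodoaniline; 15 3-chloro-3-methylbut-1-yne
Product: 16 2-iodo-N-(2-methylbut-3-yn-2-yl)aniline
Conditions: CuCl (cat.), Cu powder, Et3N, THF/H2O, rt
Reagents that add atoms: none
Why: Copper-catalysed propargylic amination of a tertiary propargylic chloride, the standard way to N-(1,1-dimethylpropargyl)anilines, which should tolerate the aryl iodide at room temperature.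

Step 8
Reactants: 16 2-iodo-N-(2-methylbut-3-yn-2-yl)aniline
Product: 17 2-iodo-N-(2-methylbut-3-en-2-yl)aniline
Conditions: H2 (1 atm), Pd/CaCO3 poisoned with Pb(OAc)2 (Lindlar catalyst), quinoline, EtOAc, rt, stopped after one equivalent of H2
Reagents that add atoms: none
Why: Lindlar semi-hydrogenation, in which the terminal alkyne is reduced much faster than the alkene and the poisoned palladium should be slow to cleave the C–I bond.

Step 9
Reactants: 17 2-iodo-N-(2-methylbut-3-en-2-yl)aniline
Product: 18 2-iodo-6-(3-methylbut-2-en-1-yl)aniline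
Conditions: TsOH·H2O, MeCN/H2O (10:1), 80 °C
Reagents that add atoms: none
Why: Acid-accelerated aromatic aza-Claisen ([3,3]) rearrangement of the N-(1,1-dimethylallyl)anilinium ion, which delivers the allyl unit with inversion to the only free ortho carbon and so gives the linear prenyl group at C6.

Step 10
Reactants: 13 tert-butyl 3-[2,5-dimethoxy-3,6-bis(methoxymethoxy)-4-(trimethylsilylethynyl)phenyl]indole-1-carboxylate; 18 2-iodo-6-(3-methylbut-2-en-1-yl)aniline
Product: 19 tert-butyl 3-{2,5-dimethoxy-3,6-bis(methoxymethoxy)-4-[7-(3-methylbut-2-en-1-yl)-2-(trimethylsilyl)-1H-indol-3-yl]phenyl}indole-1-carboxylate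
Conditions: Pd(OAc)2 (10 mol %), LiCl, Na2CO3, DMF, 100 °C, 18 in slight excess
Reagents that add atoms: none
Why: Pd(OAc)2 is reduced in the flask to zerovalent palladium, which inserts into the C–I bond of 18; the arylpalladium iodide then adds syn across the alkyne of 13, the aryl carbon (future C3a) bonding to the alkyne carbon that carries the central ring (future C3) and palladium to the silyl-bearing carbon (future C2). The aniline nitrogen then displaces halide on palladium to give a six-membered azapalladacycle, and C–N reductive elimination forms N1–C2 and releases the catalyst. The closest known reaction type is the Larock heteroannulation of 2-iodoanilines with aryl(trimethylsilyl)alkynes, which gives 3-aryl-2-silylindoles. The pyrrole ring of indole B thus closes by reductive elimination from the six-membered palladacycle, a formal [3+2] union of the C–C–N unit of the aniline with the two alkyne carbons, and no stereocentre is formed. The selectivity needed is the regiochemistry of insertion, which the trimethylsilyl group should secure by taking the carbon next to palladium for steric and electronic reasons, so that it ends at C2 beside nitrogen. The prenyl alkene is trisubstituted and meta to iodine and should not enter a Heck reaction, and the MOM, Boc and methyl ether groups are inert to carbonate in DMF.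

Step 11
Reactants: 19 tert-butyl 3-{2,5-dimethoxy-3,6-bis(methoxymethoxy)-4-[7-(3-methylbut-2-en-1-yl)-2-(trimethylsilyl)-1H-indol-3-yl]phenyl}indole-1-carboxylate
Product: 21 3-[4-(1H-indol-3-yl)-2,5-dimethoxy-3,6-bis(methoxymethoxy)phenyl]-7-(3-methylbut-2-en-1-yl)-1H-indole, via C2-desilylated N-Boc bisindole 20 (not isolated)
Conditions: Bu4NF, THF, 50 °C; then NaOMe (cat.), MeOH, rt
Reagents that add atoms: none
Why: Fluoride-mediated protodesilylation of the 2-silylindole followed by methoxide-catalysed methanolysis of the indole N-carbamate, both under basic conditions that should leave the MOM ethers and the prenyl group alone.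

Step 12
Reactants: 21 3-[4-(1H-indol-3-yl)-2,5-dimethoxy-3,6-bis(methoxymethoxy)phenyl]-7-(3-methylbut-2-en-1-yl)-1H-indole
Product: 23 2-(1H-indol-3-yl)-3,6-dimethoxy-5-[7-(3-methylbut-2-en-1-yl)-1H-indol-3-yl]-1,4-benzoquinone, via hydroquinone 22 (not isolated)
Conditions: ZnBr2, n-PrSH, CH2Cl2, 0 °C to rt, short reaction time; then aqueous work-up, air (O2), EtOAc, rt
Reagents that add atoms: none
Why: Lewis-acid and thiol cleavage of the MOM ethers (ZnBr2 activates the acetal, the thiol traps the methoxymethyl cation) is brief and mild enough to spare the prenyl group and the free indoles, and the electron-rich hydroquinone should autoxidise in air, so no strong oxidant meets the indoles.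

**Compound list**

1 | 2,5-dimethoxy-1,4-benzoquinone | COC1=CC(=O)C(OC)=CC1=O | starting material
2 | 2,5-dimethoxybenzene-1,4-diol | COc1cc(O)c(OC)cc1O | intermediate
3 | 1,4-dimethoxy-2,5-bis(methoxymethoxy)benzene | COCOc1cc(OC)c(OCOC)cc1OC | intermediate
4 | [2,5-dimethoxy-3,6-bis(methoxymethoxy)phenyl]lithium | [Li]c1c(OC)c(OCOC)cc(OC)c1OCOC | intermediate
5 | 1-iodo-2,5-dimethoxy-3,6-bis(methoxymethoxy)benzene | COCOc1c(I)c(OC)c(OCOC)cc1OC | intermediate
6 | trimethylsilylacetylene | C#C[Si](C)(C)C | starting material
7 | {[2,5-dimethoxy-3,6-bis(methoxymethoxy)phenyl]ethynyl}trimethylsilane | COCOc1c(C#C[Si](C)(C)C)c(OC)c(OCOC)cc1OC | intermediate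
8 | indole | c1ccc2[nH]ccc2c1 | starting material
9 | 3-iodoindole | Ic1c[nH]c2ccccc12 | intermediate
10 | tert-butyl 3-iodoindole-1-carboxylate | CC(C)(C)OC(=O)n1cc(I)c2ccccc12 | intermediate
11 | [2,5-dimethoxy-3,6-bis(methoxymethoxy)-4-(trimethylsilylethynyl)phenyl]lithium | COCOc1c(C#C[Si](C)(C)C)c(OC)c(OCOC)c([Li])c1OC | intermediate
12 | [2,5-dimethoxy-3,6-bis(methoxymethoxy)-4-(trimethylsilylethynyl)phenyl]zinc chloride | COCOc1c(C#C[Si](C)(C)C)c(OC)c(OCOC)c([Zn]Cl)c1OC | intermediate
13 | tert-butyl 3-[2,5-dimethoxy-3,6-bis(methoxymethoxy)-4-(trimethylsilylethynyl)phenyl]indole-1-carboxylate | COCOc1c(C#C[Si](C)(C)C)c(OC)c(OCOC)c(-c2cn(C(=O)OC(C)(C)C)c3ccccc23)c1OC | intermediate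
14 | 2-iodoaniline | Nc1ccccc1I | starting material
15 | 3-chloro-3-methylbut-1-yne | C#CC(C)(C)Cl | starting material
16 | 2-iodo-N-(2-methylbut-3-yn-2-yl)aniline | CC(C)(C#C)Nc1ccccc1I | intermediate
17 | 2-iodo-N-(2-methylbut-3-en-2-yl)aniline | CC(C)(C=C)Nc1ccccc1I | intermediate
18 | 2-iodo-6-(3-methylbut-2-en-1-yl)aniline | Nc1c(I)cccc1CC=C(C)C | intermediate
19 | tert-butyl 3-{2,5-dimethoxy-3,6-bis(methoxymethoxy)-4-[7-(3-methylbut-2-en-1-yl)-2-(trimethylsilyl)-1H-indol-3-yl]phenyl}indole-1-carboxylate | COCOc1c(-c2c([Si](C)(C)C)[nH]c3c(CC=C(C)C)cccc23)c(OC)c(OCOC)c(-c2cn(C(=O)OC(C)(C)C)c3ccccc23)c1OC | intermediate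
20 | tert-butyl 3-{2,5-dimethoxy-3,6-bis(methoxymethoxy)-4-[7-(3-methylbut-2-en-1-yl)-1H-indol-3-yl]phenyl}indole-1-carboxylate | COCOc1c(-c2c[nH]c3c(CC=C(C)C)cccc23)c(OC)c(OCOC)c(-c2cn(C(=O)OC(C)(C)C)c3ccccc23)c1OC | intermediate
21 | 3-[4-(1H-indol-3-yl)-2,5-dimethoxy-3,6-bis(methoxymethoxy)phenyl]-7-(3-methylbut-2-en-1-yl)-1H-indole | COCOc1c(-c2c[nH]c3c(CC=C(C)C)cccc23)c(OC)c(OCOC)c(-c2c[nH]c3ccccc23)c1OC | intermediate
22 | 2-(1H-indol-3-yl)-3,6-dimethoxy-5-[7-(3-methylbut-2-en-1-yl)-1H-indol-3-yl]benzene-1,4-diol | COc1c(O)c(-c2c[nH]c3c(CC=C(C)C)cccc23)c(OC)c(O)c1-c1c[nH]c2ccccc12 | intermediate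
23 | 2-(1H-indol-3-yl)-3,6-dimethoxy-5-[7-(3-methylbut-2-en-1-yl)-1H-indol-3-yl]-1,4-benzoquinone | COC1=C(c2c[nH]c3ccccc23)C(=O)C(OC)=C(c2c[nH]c3c(CC=C(C)C)cccc23)C1=O | target

**Count and risks**

Total step count: 12. Longest linear sequence: 8 steps (steps 1, 2, 3, 4, 6, 10, 11, 12).

Steps most likely to fail:

1. Step 10. Carbopalladation of the alkyne may be slow or go with the wrong orientation, because the alkyne carbon that must take the aryl group is shielded by the two ortho substituents of the hexasubstituted ring; the arylpalladium species would then be lost to reduction or oligomerisation. The fallback sets out from 13 and builds the same two bonds by condensation and Heck closure instead of alkyne insertion. Bu4NF buffered with AcOH (THF, 0 °C) should remove only the alkynyl silyl group and give tert-butyl 3-[4-ethynyl-2,5-dimethoxy-3,6-bis(methoxymethoxy)phenyl]indole-1-carboxylate F1. Anti-Markovnikov hydroboration with dicyclohexylborane and oxidation with NaBO3·4H2O should give the arylacetaldehyde tert-butyl 3-[2,5-dimethoxy-3,6-bis(methoxymethoxy)-4-(2-oxoethyl)phenyl]indole-1-carboxylate F2. Annulation of F2 with 18 (Pd(OAc)2, DABCO, DMF, 85 °C) proceeds by enamine formation (N1–C2) and intramolecular Heck reaction (C3–C3a); it should give the 2-unsubstituted indole directly and so comes back to the route at 20, which the methoxide part of step 11 converts to 21.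

2. Step 6. n-BuLi may attack the silylalkyne (addition across the triple bond or attack at silicon) in competition with deprotonation of the crowded ring C–H, and the di-ortho-substituted arylzinc may couple slowly. The fallback sets out from 7 and reverses the polarity of the coupling so that no organolithium meets the alkyne. Electrophilic iodination of the electron-rich ring C–H (N-iodosuccinimide, CF3CO2H cat., MeCN, 0 °C) should give {[4-iodo-2,5-dimethoxy-3,6-bis(methoxymethoxy)phenyl]ethynyl}trimethylsilane F3. Zinc insertion into 10 (Zn dust, LiCl, THF, rt) should give [1-(tert-butoxycarbonyl)indol-3-yl]zinc iodide F4. Negishi coupling of F3 with F4 (Pd(PPh3)4, THF, 60 °C) comes back to the route at 13.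

3. Step 8. Hydrogenolysis of the C–I bond or over-reduction to the saturated amine may accompany the semi-hydrogenation on palladium. The fallback sets out from 14 and avoids hydrogenation altogether. N-Allylation (allyl bromide, K2CO3, DMF, rt) should give N-allyl-2-iodoaniline F5. Lewis-acid-promoted aromatic aza-Claisen rearrangement (BF3·OEt2, sulfolane, 150 °C) should give 2-allyl-6-iodoaniline F6. Cross-metathesis of F6 with 2-methylbut-2-ene (second-generation Grubbs catalyst, (H2IMes)(PCy3)Cl2Ru=CHPh, CH2Cl2, 40 °C) comes back to the route at 18, replacing steps 7 to 9.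

**Further compounds**

F1 | step 10 | tert-butyl 3-[4-ethynyl-2,5-dimethoxy-3,6-bis(methoxymethoxy)phenyl]indole-1-carboxylate | COCOc1c(C#C)c(OC)c(OCOC)c(-c2cn(C(=O)OC(C)(C)C)c3ccccc23)c1OC
F2 | step 10 | tert-butyl 3-[2,5-dimethoxy-3,6-bis(methoxymethoxy)-4-(2-oxoethyl)phenyl]indole-1-carboxylate | COCOc1c(CC=O)c(OC)c(OCOC)c(-c2cn(C(=O)OC(C)(C)C)c3ccccc23)c1OC
F3 | step 6 | {[4-iodo-2,5-dimethoxy-3,6-bis(methoxymethoxy)phenyl]ethynyl}trimethylsilane | COCOc1c(C#C[Si](C)(C)C)c(OC)c(OCOC)c(I)c1OC
F4 | step 6 | [1-(tert-butoxycarbonyl)indol-3-yl]zinc iodide | CC(C)(C)OC(=O)n1cc([Zn]I)c2ccccc12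
F5 | step 8 | N-allyl-2-iodoaniline | C=CCNc1ccccc1I
F6 | step 8 | 2-allyl-6-iodoaniline | Nc1c(I)cccc1CC=C
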